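## The problem

The target 29 is a head-to-tail dimer of 3-O-caffeoylquinic acid. C7 of ring A is esterified to the tertiary O1 of ring B; ring A keeps a free tertiary hydroxyl at C1 and ring B a free carboxyl at C7. Each ring also carries a caffeoyl ester on O3 and a free cis-4,5-diol.

Both rings have the same configuration, and it is the mirror image of natural (−)-quinic acid 1: O3 is cis to C7, and O4 and O5 are cis to O1. Compound 1 therefore supplies the skeleton and the sense at C1 and C4, but C3 and C5 must both be inverted.

The hardest bond is the inter-ring ester, which joins a hindered tertiary α-hydroxy acid to a tertiary alcohol that is itself α to a carboxyl. Bimolecular acylation is unfavourable here, and activating either carboxyl invites lactonisation by the cis O3.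

Within a ring, C1 and C4 can steer the rest. C5 can be inverted by an SN2 step, the inverted O5–H can direct an oxidant to its own face of a C3=C4 alkene, and the C1 carboxyl can then deliver O3 from the opposite face. C1 of ring B is created when the rings are joined, and there the cis-fused 4,5-acetonide has to control the new centre.

Several groups will not survive rough treatment:
- the caffeoyl esters migrate to neighbouring hydroxyls and cleave under base, their catechols oxidise, and their alkenes rule out late hydrogenation;
- a free O3–H cis to C7 can expel the other ring by lactonisation;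
- a β-oxygenated cyclohexanone eliminates under base.

The enabling feature is C1 of ring B, which bears an acyloxy group (O1–C7 of ring A) and a carboxyl (C7 of ring B). This α-acyloxy acid pattern is what a Passerini reaction gives from an acid (ring A), a ketone (C1 of ring B) and an isocyanide carbon (future C7 of ring B). Because the two rings are identical, that ketone is simply the ring A acid without its carboxyl.

## Retrosynthesis

**Caffeoyl esters and final unmasking.** Target 29 is traced to its bis-acetonide 28 and then to the penta-allyl compound 27. Cutting the two O3–acyl bonds of 27 gives diol 23 and two molecules of acid 26, which comes from caffeic acid 24 through triallyl compound 25. The caffeoyl esters are the most fragile part, so they go on last. With O4 and O5 tied up as acetonides, the two O3–H groups are the only reactive hydroxyls in 23, and the tertiary O1–H of ring A is too hindered to compete. Allyl groups on the phenols and on the ring B carboxyl leave together under neutral palladium catalysis, and the acetonides are removed last in acid, where acyl migration is slow.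

**Ring B carboxyl.** Diol 23 comes from the bis-silyl allyl ester 22, and 22 from the Passerini adduct 19 through aminoanilide 20 and acylbenzotriazole 21. The amide of 19 must become a carboxyl derivative without base, because an α-acyloxy amide loses or migrates its ester under alkoxide or hydroxide. Convertible isocyanides whose amides are cleaved that way were therefore set aside in favour of 2-nitrophenyl isocyanide 17. Its anilide is activated by reduction and diazotisation and then transfers the acyl group under mild catalysis. The reduction is placed before the cinnamate alkenes arrive.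

**Key disconnection.** Adduct 19 is cut at C1–C7 of ring B and at C7(A)–O1(B), giving acid 13, ketone 14 and isocyanide 17. The neighbouring cut, through the ester alone, would require bimolecular acylation of a tertiary alcohol by a tertiary acid. The three-component cut makes that ester by an intramolecular acyl shift and sets C1 of ring B in the same step. The forward reaction must choose the correct face of 14, tolerate the free tertiary hydroxyl of 13, and leave an amide that can be converted later.

**One unit for both rings.** Ketone 14 is acid 13 without C7, so it is obtained from 13 by oxidative decarboxylation. Acid 13 comes from lactone 10 by opening the lactone and silylating O3. A single intermediate thus feeds both halves.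

**Editing C3 and C5.** Lactone 10 is the acetonide of ent-quinide 9. Cutting the C7–O3 lactone bond and viewing O4 as a former epoxide oxygen leads to epoxy acid 8 and then to alkene acid 7. The O5–H of 7 is cis to O1–H, so it arises from nitrobenzoate 6, which is the Mitsunobu inversion product of allylic alcohol 5. Inverting C3 and C5 directly on the saturated acid would require telling three secondary hydroxyls apart. Removing O3 and O4 first leaves O5–H as the only secondary alcohol, and O3 and O4 then return together in one stereospecific operation.

**Alkene from the pool.** Hydroxy ester 5 comes from bicyclic alkene lactone 4, 4 from thionocarbonate 3 by Corey–Winter elimination, 3 from quinide 2, and 2 from (−)-quinic acid 1. Lactone 2 masks O5 and the carboxyl while the cis-3,4-diol is excised.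

**Isocyanide.** Isocyanide 17 comes from formamide 16 by dehydration, and 16 from 2-nitroaniline 15.

## Roads not taken

**Alternative 1:** The C4–C5 bond of one ring is cut, which leads to acyclic dialdehyde A1: C4 and C5 are formyl groups, C1 is quaternary with a MOM ether and a methyl ester, and C3 carries a benzyl ether. In the forward step SmI2 reduces an aldehyde to a ketyl that adds to the other aldehyde, closing the six-membered ring and giving cis-diol A2 through the chelated samarium diolate.
- Merits: the mirror-image series is reached directly by asymmetric synthesis, with no inversion of pool centres, and the cis-diol comes in one step.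
- Weak points: A1 needs C1 and C3 set on an open chain, its β-alkoxy aldehyde can eliminate, and the diol must form anti to O3 with only 1,3-induction to ensure it. The ring must be built once per monomer, and the inter-ring ester is not addressed.
- Comparison: for absolute configuration this road is better placed than the chosen plan, which spends steps 4 to 7 correcting C3 and C5. The chosen plan sets against that a single pool-derived intermediate (10) for both rings and a key step that forms the difficult ester together with C1–C7 of ring B.

**Alternative 2:** The C1–C6 bond is cut, giving diketo ester A4, which is prepared from diethyl L-tartrate A3. In the forward step the enamine of the C6 methyl ketone adds to the C1 keto-ester carbonyl and gives aldol A5, as in the biosynthesis of dehydroquinate.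
- Merits: a cheap pool of the correct absolute sense for the trans C3/C4 pair, a short chain assembly, and C1 formed with its carboxyl in place.
- Weak points: the C2 methylene between the keto ester and C3 is the more acidic site, and its enolisation leads to loss of O3 or to the wrong aldol. Facial control at C1 depends on a trans-fused acetonide in a ring that is still forming. A5 is a β-hydroxy ketone that dehydrates easily, C5 still needs a cis-selective reduction, and the 3,4-acetonide is the wrong protecting pattern for a target with O3 acylated. The inter-ring ester again remains unsolved.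
- Comparison: this road reaches a monomer in fewer steps than the seven from 1 to 10. The chosen plan sets against that two inherited centres (C1, C4) and two stereospecifically installed ones (C3, C5), where this road has three centres resting on uncertain selectivity.

**Alternative 3:** The two C3–O bonds are cut so that each O3 arrives with its caffeoyl group. The precursor is dimer A6, which has a 3,4-epoxide cis to O5–H in each ring. With Ti(OiPr)4, two molecules of acid 26 open the epoxides at C3 with inversion and give penta-allyl compound A7.
- Merits: a convergent late stage that sets C3 while installing the ester, with no silyl ethers or acetonides; the endgame would be about three steps shorter than steps 15 and 18 to 20.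
- Weak points: in A6 each epoxide sits beside a C7 carbonyl, exactly as in 8, so intramolecular opening at C3 competes and in ring A would expel ring B. The titanium alkoxide can transesterify, and a caffeoyl group on O3 can migrate to the new O4–H. A6 itself still needs the inter-ring ester, now with two epoxides present.
- Comparison: if the intermolecular opening could be made to win, this would be the more economical endgame. The chosen plan sets against it an intramolecular, fully regiocontrolled delivery of O3 and acetonides that block acyl migration.

Key step: step 12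

Remark: the configuration is taken exactly as drawn, so "ent-quinic" below means the mirror image of natural quinic acid. Locants are those of the target (O3 cis to C7; O4 and O5 cis to O1); they stay on the same carbon atoms back to C3, C4 and C5 of compound 1.

## Route

Step 1
Reactants: 1 (−)-quinic acid
Product: 2 1,5-quinide (lactone between C7 and O5; free 1-OH and cis-3,4-diol)
Conditions: TsOH·H2O (cat.), DMF/toluene, reflux, Dean–Stark
Reagents that add atoms: none
Why: Acid-catalysed lactonisation; only O5 is cis to the carboxyl and can bridge to C7, so the carboxyl and O5 are masked together and the cis-3,4-diol stays free.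

Step 2
Reactants: 2 1,5-quinide
Product: 3 3,4-O-thiocarbonyl-1,5-quinide
Conditions: 1,1′-thiocarbonyldiimidazole, MeCN, reflux
Reagents that add atoms: 1,1′-thiocarbonyldiimidazole, S=C(n1ccnc1)n1ccnc1
Why: Cyclic thionocarbonate formation on the cis-vicinal diol; the bridgehead tertiary hydroxyl does not react.

Step 3
Reactants: 3 3,4-O-thiocarbonyl-1,5-quinide
Product: 4 1-hydroxy-6-oxabicyclo[3.2.1]oct-3-en-7-one (3,4-didehydro-3,4-dideoxy-1,5-quinide)
Conditions: P(OMe)3, 110 °C
Reagents that add atoms: none
Why: Corey–Winter olefination; the phosphite removes sulfur and the resulting carbene loses CO2 in a syn elimination that is ideal for a cis-diol, giving the C3=C4 alkene.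

Step 4
Reactants: 4 1-hydroxy-6-oxabicyclo[3.2.1]oct-3-en-7-one
Product: 5 methyl 1,5-dihydroxycyclohex-3-ene-1-carboxylate with 5-OH cis to CO2Me
Conditions: NaOMe (cat.), MeOH, 0 °C; AcOH quench
Reagents that add atoms: methanol, CO
Why: Methanolysis of the strained allylic lactone by acyl attack; C1 has no α-hydrogen, so nothing can epimerise or eliminate, and O5–H is released with its original configuration.

Step 5
Reactants: 5 methyl 1,5-dihydroxycyclohex-3-ene-1-carboxylate (5-OH cis to CO2Me)
Product: 6 methyl 1-hydroxy-5-(4-nitrobenzoyloxy)cyclohex-3-ene-1-carboxylate with the acyloxy group cis to 1-OH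
Conditions: 4-nitrobenzoic acid, PPh3, DIAD, THF, 0 °C → rt
Reagents that add atoms: 4-nitrobenzoic acid, O=C(O)c1ccc(cc1)[N+](=O)[O-]
Why: Mitsunobu inversion; the carboxylate displaces the oxyphosphonium at C5 by SN2, which places O5 cis to O1, and the tertiary hydroxyl is not activated.

Step 6
Reactants: 6 methyl 1-hydroxy-5-(4-nitrobenzoyloxy)cyclohex-3-ene-1-carboxylate
Product: 7 1,5-dihydroxycyclohex-3-ene-1-carboxylic acid with 5-OH cis to 1-OH
Conditions: LiOH, THF/H2O, 0 °C → rt; 1 M HCl to pH 2
Reagents that add atoms: lithium hydroxide, [Li+].[OH-]
Why: Saponification of both esters by acyl–oxygen cleavage, so the inverted C5 is untouched.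

Step 7
Reactants: 7 1,5-dihydroxycyclohex-3-ene-1-carboxylic acid (5-OH cis to 1-OH)
Product: 10 4,5-O-isopropylidene-ent-quinide, via epoxy acid 8 (not isolated), via ent-quinide 9 (not isolated)
Conditions: mCPBA, MeCN, 0 °C → rt; then 2,2-dimethoxypropane, TsOH·H2O (cat.), acetone, rt
Reagents that add atoms: mCPBA, O=C(OO)c1cccc(Cl)c1; 2,2-dimethoxypropane, COC(C)(C)OC
Why: Hydroxyl-directed peracid epoxidation: the allylic O5–H and the homoallylic O1–H lie on the same face and deliver the oxidant there, so the epoxide forms trans to the carboxyl. The carboxyl then opens the epoxide at C3 from the rear (trans-diaxial, bicyclo[3.2.1] γ-lactone), which sets O3 cis to C7 and leaves O4 cis to O5 and O1. The cis-4,5-diol of the water-soluble lactone 9 is ketalised in the same flask.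

Step 8
Reactants: 10 4,5-O-isopropylidene-ent-quinide
Product: 13 3-O-(tert-butyldimethylsilyl)-4,5-O-isopropylidene-ent-quinic acid (ring A acid), via lithium carboxylate 11 (not isolated), via silyl ester 12 (not isolated)
Conditions: LiOH·H2O, THF/H2O, 0 °C, evaporate; TBSCl, imidazole, DMF, rt; K2CO3, MeOH/H2O, 0 °C; dilute HCl to pH 4
Reagents that add atoms: lithium hydroxide, [Li+].[OH-]; tert-butyldimethylsilyl chloride, C[Si](C)(Cl)C(C)(C)C
Why: Hydroxide opens the lactone at the acyl carbon, the carboxylate and the secondary O3–H are silylated while the tertiary O1–H is not, and the much more labile silyl ester is cleaved selectively by mild carbonate solvolysis.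

Step 9
Reactants: 13 ring A acid
Product: 14 3-(tert-butyldimethylsilyloxy)-4,5-(isopropylidenedioxy)cyclohexanone with the silyloxy group trans to the neighbouring acetonide oxygen (ring B ketone)
Conditions: Pb(OAc)4, CH2Cl2, 0 °C → rt
Reagents that add atoms: none
Why: Oxidative decarboxylation of an α-hydroxy acid by lead tetraacetate, a glycol-cleavage-type fragmentation that removes C7 and leaves C3 to C5 untouched; the non-basic medium spares the β-silyloxy ketone.

Step 10
Reactants: 15 2-nitroaniline
Product: 16 N-(2-nitrophenyl)formamide
Conditions: HCO2H (neat), 100 °C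
Reagents that add atoms: formic acid, O=CO
Why: N-Formylation of a weakly basic aniline by heating in formic acid.

Step 11
Reactants: 16 N-(2-nitrophenyl)formamide
Product: 17 2-nitrophenyl isocyanide
Conditions: POCl3, Et3N, CH2Cl2, −20 → 0 °C; used at once
Reagents that add atoms: none
Why: Standard dehydration of a formamide to an isocyanide through its O-phosphorylated imidate.

Step 12
Reactants: 13 ring A acid; 14 ring B ketone; 17 2-nitrophenyl isocyanide
Product: 19 diquinate 2-nitroanilide (ring A acyl on O1 of ring B; ring B C7 as N-(2-nitrophenyl)amide; both O3 as TBS ethers; both 4,5-diols as acetonides), via O-acyl imidate 18 (not isolated)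
Conditions: CH2Cl2 (about 1 M), rt → 35 °C, 48–72 h
Reagents that add atoms: none
Why: Passerini three-component reaction: acid 13 activates the carbonyl of 14 by hydrogen bonding, the isocyanide carbon of 17 adds to C1, and the carboxylate adds to the nitrilium carbon to give O-acyl imidate 18. A Mumm-type 1,4 O→O acyl shift through a five-membered transition state then moves the ring A acyl group onto the adjacent tertiary O1 of ring B, so the congested ester forms intramolecularly and irreversibly. The closest known reaction type is the Passerini reaction of cyclohexanones with carboxylic acids and aryl or convertible isocyanides. No ring is closed; two skeletal bonds (C1–C7 of ring B and C7(A)–O1(B)) and one stereocentre (C1 of ring B) are formed. That centre is set by the substrate: in the preferred chair of 14 the silyloxy group at C3 and O4 are equatorial and O5 of the cis-fused dioxolane is axial, which screens the axial trajectory on its face, so the rod-shaped isocyanide should enter equatorially. C7 then ends up cis to O3 and O1 axial, cis to O4 and O5, as in the target. The step also needs acyl transfer to oxygen and not to the imidate nitrogen, which the five-membered geometry to the neighbouring hydroxyl favours. The weak nucleophilicity of the nitroaryl isocyanide is offset by high concentration and by the acidity of the α-hydroxy acid, whose own tertiary hydroxyl is too hindered to intervene.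

Step 13
Reactants: 19 diquinate 2-nitroanilide
Product: 20 diquinate 2-aminoanilide
Conditions: H2 (1 atm), 10% Pd/C, EtOAc, rt
Reagents that add atoms: none
Why: Catalytic hydrogenation of an aryl nitro group; at this stage the molecule has no alkene or benzylic group, which is why the reduction precedes caffeoylation.

Step 14
Reactants: 20 diquinate 2-aminoanilide
Product: 22 diquinate allyl ester (ring B C7 as allyl ester; TBS ethers and acetonides unchanged), via N-acylbenzotriazole 21 (not isolated)
Conditions: isoamyl nitrite, AcOH, CH2Cl2, 0 °C → rt; concentrate; allyl alcohol, Et3N, DMAP, CH2Cl2, 40 °C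
Reagents that add atoms: allyl alcohol, C=CCO; isoamyl nitrite, CC(C)CCON=O (nitrogen of intermediate 21 only)
Why: Diazotisation of the aniline and capture of the diazonium by the amide nitrogen give an N-acylbenzotriazole without any base, so the α-acyloxy amide cannot lose or shift its ester. This activated amide then transfers its acyl group to allyl alcohol under DMAP catalysis much faster than the hindered esters react.

Step 15
Reactants: 22 diquinate allyl ester
Product: 23 diquinate allyl ester 3,3′-diol (free O3–H in both rings)
Conditions: HF·pyridine, pyridine/THF, 0 °C → rt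
Reagents that add atoms: none
Why: Fluoride cleavage of the two secondary silyl ethers in a buffered, slightly acidic medium; acetonides and esters are stable, and the absence of a basic alkoxide keeps O3 from lactonising onto C7.

Step 16
Reactants: 24 caffeic acid
Product: 25 allyl (E)-3-[3,4-bis(allyloxy)phenyl]prop-2-enoate
Conditions: allyl bromide, K2CO3, DMF, 50 °C
Reagents that add atoms: allyl bromide, C=CCBr
Why: Williamson alkylation of both phenols and of the carboxylate.

Step 17
Reactants: 25 allyl 3,4-bis(allyloxy)cinnamate
Product: 26 (E)-3-[3,4-bis(allyloxy)phenyl]prop-2-enoic acid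
Conditions: NaOH, MeOH/THF/H2O, rt; 1 M HCl
Reagents that add atoms: sodium hydroxide, [Na+].[OH-]
Why: Saponification of the allyl ester; the aryl allyl ethers are inert to hydroxide.

Step 18
Reactants: 23 diquinate allyl ester 3,3′-diol; 26 3,4-bis(allyloxy)cinnamic acid (2.4 equiv)
Product: 27 penta-allyl bis-acetonide of the target (both O3 acylated by 3,4-bis(allyloxy)cinnamoyl)
Conditions: EDC·HCl, DMAP, CH2Cl2, 0 °C → rt
Reagents that add atoms: none
Why: Steglich esterification of the two secondary O3–H groups with retention at C3; the acetonides block O4 and O5, and the tertiary O1–H of ring A is too hindered for the O-acylisourea/DMAP system.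

Step 19
Reactants: 27 penta-allyl bis-acetonide
Product: 28 bis-acetonide of the target (free catechols and free ring B carboxyl)
Conditions: Pd(PPh3)4 (cat.), morpholine, THF, rt, argon
Reagents that add atoms: none
Why: Tsuji–Trost deallylation: zerovalent palladium ionises the allyl ester and the four aryl allyl ethers, and morpholine traps the allyl groups. The acetonides are still in place, so no caffeoyl migration can occur in the presence of the amine.

Step 20
Reactants: 28 bis-acetonide of the target
Product: 29 target CNP0107948.2
Conditions: TFA/H2O (9:1), 0 °C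
Reagents that add atoms: none
Why: Acid hydrolysis of the two isopropylidene acetals; the acidic medium suppresses acyl migration and no stereocentre is involved.

## Compound list

1 | (−)-quinic acid, (1S,3R,4S,5R)-1,3,4,5-tetrahydroxycyclohexane-1-carboxylic acid | O[C@]1(C(=O)O)C[C@@H](O)[C@H](O)[C@H](O)C1 | starting material
2 | 1,5-quinide (lactone C7–O5 of natural quinic acid) | O[C@@]12C[C@@H](OC1=O)[C@H](O)[C@H](O)C2 | intermediate
3 | 3,4-O-thiocarbonyl-1,5-quinide | O[C@@]12C[C@@H](OC1=O)[C@@H]3OC(=S)O[C@@H]3C2 | intermediate
4 | 1-hydroxy-6-oxabicyclo[3.2.1]oct-3-en-7-one (lactone oxygen on C5, natural sense) | O[C@@]12C[C@@H](OC1=O)C=CC2 | intermediate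
5 | methyl 1,5-dihydroxycyclohex-3-ene-1-carboxylate, 5-OH cis to CO2Me | O[C@]1(C(=O)OC)C[C@@H](O)C=CC1 | intermediate
6 | methyl 1-hydroxy-5-(4-nitrobenzoyloxy)cyclohex-3-ene-1-carboxylate, acyloxy cis to 1-OH | O[C@]1(C(=O)OC)C[C@H](OC(=O)c2ccc(cc2)[N+](=O)[O-])C=CC1 | intermediate
7 | 1,5-dihydroxycyclohex-3-ene-1-carboxylic acid, 5-OH cis to 1-OH | O[C@]1(C(=O)O)C[C@H](O)C=CC1 | intermediate
8 | 3,4-epoxy-1,5-dihydroxycyclohexane-1-carboxylic acid, epoxide oxygen cis to both hydroxyls and trans to CO2H | O[C@]1(C(=O)O)C[C@H](O)[C@@H]2O[C@@H]2C1 | intermediate (not isolated)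
9 | ent-quinide (mirror image of 2: lactone C7–O3, cis-4,5-diol cis to 1-OH) | O[C@]12C[C@H](OC1=O)[C@@H](O)[C@@H](O)C2 | intermediate (not isolated)
10 | 4,5-O-isopropylidene-ent-quinide | O[C@]12C[C@H](OC1=O)[C@H]3OC(C)(C)O[C@H]3C2 | intermediate
11 | lithium 4,5-O-isopropylidene-ent-quinate | O[C@@]1(C(=O)[O-])C[C@H](O)[C@H]2OC(C)(C)O[C@H]2C1.[Li+] | intermediate (not isolated)
12 | tert-butyldimethylsilyl 3-O-TBS-4,5-O-isopropylidene-ent-quinate | O[C@@]1(C(=O)O[Si](C)(C)C(C)(C)C)C[C@H](O[Si](C)(C)C(C)(C)C)[C@H]2OC(C)(C)O[C@H]2C1 | intermediate (not isolated)
13 | 3-O-TBS-4,5-O-isopropylidene-ent-quinic acid (ring A acid) | O[C@@]1(C(=O)O)C[C@H](O[Si](C)(C)C(C)(C)C)[C@H]2OC(C)(C)O[C@H]2C1 | intermediate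
14 | 3-(tert-butyldimethylsilyloxy)-4,5-(isopropylidenedioxy)cyclohexanone, silyloxy trans to O4 (ring B ketone) | O=C1C[C@H](O[Si](C)(C)C(C)(C)C)[C@H]2OC(C)(C)O[C@H]2C1 | intermediate
15 | 2-nitroaniline | Nc1ccccc1[N+](=O)[O-] | starting material
16 | N-(2-nitrophenyl)formamide | O=CNc1ccccc1[N+](=O)[O-] | intermediate
17 | 2-nitrophenyl isocyanide | [C-]#[N+]c1ccccc1[N+](=O)[O-] | intermediate
18 | O-acyl imidate from 13, 14 and 17 (ring A acyl on the imidate oxygen; ring B C1 with free OH cis to O4/O5) | O[C@@]1(C(=O)OC(=Nc2ccccc2[N+](=O)[O-])[C@]3(O)C[C@H](O[Si](C)(C)C(C)(C)C)[C@H]4OC(C)(C)O[C@H]4C3)C[C@H](O[Si](C)(C)C(C)(C)C)[C@H]5OC(C)(C)O[C@H]5C1 | intermediate (not isolated)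
19 | diquinate 2-nitroanilide (Passerini adduct) | O[C@@]1(C(=O)O[C@@]2(C(=O)Nc3ccccc3[N+](=O)[O-])C[C@H](O[Si](C)(C)C(C)(C)C)[C@H]4OC(C)(C)O[C@H]4C2)C[C@H](O[Si](C)(C)C(C)(C)C)[C@H]5OC(C)(C)O[C@H]5C1 | intermediate
20 | diquinate 2-aminoanilide | O[C@@]1(C(=O)O[C@@]2(C(=O)Nc3ccccc3N)C[C@H](O[Si](C)(C)C(C)(C)C)[C@H]4OC(C)(C)O[C@H]4C2)C[C@H](O[Si](C)(C)C(C)(C)C)[C@H]5OC(C)(C)O[C@H]5C1 | intermediate
21 | diquinate N-acylbenzotriazole (ring B C7 on N1 of benzotriazole) | O[C@@]1(C(=O)O[C@@]2(C(=O)n3nnc4ccccc43)C[C@H](O[Si](C)(C)C(C)(C)C)[C@H]5OC(C)(C)O[C@H]5C2)C[C@H](O[Si](C)(C)C(C)(C)C)[C@H]6OC(C)(C)O[C@H]6C1 | intermediate (not isolated)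
22 | diquinate allyl ester (bis-TBS, bis-acetonide) | O[C@@]1(C(=O)O[C@@]2(C(=O)OCC=C)C[C@H](O[Si](C)(C)C(C)(C)C)[C@H]3OC(C)(C)O[C@H]3C2)C[C@H](O[Si](C)(C)C(C)(C)C)[C@H]4OC(C)(C)O[C@H]4C1 | intermediate
23 | diquinate allyl ester 3,3′-diol (bis-acetonide) | O[C@@]1(C(=O)O[C@@]2(C(=O)OCC=C)C[C@H](O)[C@H]3OC(C)(C)O[C@H]3C2)C[C@H](O)[C@H]4OC(C)(C)O[C@H]4C1 | intermediate
24 | caffeic acid | O=C(O)/C=C/c1ccc(O)c(O)c1 | starting material
25 | allyl (E)-3-[3,4-bis(allyloxy)phenyl]prop-2-enoate | C=CCOC(=O)/C=C/c1ccc(OCC=C)c(OCC=C)c1 | intermediate
26 | (E)-3-[3,4-bis(allyloxy)phenyl]prop-2-enoic acid | O=C(O)/C=C/c1ccc(OCC=C)c(OCC=C)c1 | intermediate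
27 | penta-allyl bis-acetonide of the target | O[C@@]1(C(=O)O[C@@]2(C(=O)OCC=C)C[C@H](OC(=O)/C=C/c3ccc(OCC=C)c(OCC=C)c3)[C@H]4OC(C)(C)O[C@H]4C2)C[C@H](OC(=O)/C=C/c5ccc(OCC=C)c(OCC=C)c5)[C@H]6OC(C)(C)O[C@H]6C1 | intermediate
28 | bis-acetonide of the target | O[C@@]1(C(=O)O[C@@]2(C(=O)O)C[C@H](OC(=O)/C=C/c3ccc(O)c(O)c3)[C@H]4OC(C)(C)O[C@H]4C2)C[C@H](OC(=O)/C=C/c5ccc(O)c(O)c5)[C@H]6OC(C)(C)O[C@H]6C1 | intermediate
29 | CNP0107948.2 | O=C(/C=C/c1ccc(O)c(O)c1)O[C@H]1C[C@@](O)(C(=O)O[C@@]2(C(=O)O)C[C@H](OC(=O)/C=C/c3ccc(O)c(O)c3)[C@@H](O)[C@@H](O)C2)C[C@H](O)[C@@H]1O | target

## Step count and least certain steps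

Total: 20 steps. Longest linear sequence: 16 steps (steps 1 to 9, 12 to 15, 18 to 20). The isocyanide (steps 10, 11) and the caffeoyl donor (steps 16, 17) are two-step side branches.

**Step 12 (key step).** The most likely failures are slow addition of the electron-poor isocyanide to the hindered ketone, so that the isocyanide decays first, and incomplete facial selectivity, with some axial entry syn to the dioxolane giving the C1 epimer of ring B. A smaller risk is acyl transfer to the imidate nitrogen. The fallback gives up the three-component union and takes both C1 centres from the pool. It sets out from acid 13, which is cyclodimerised (2-chloro-1-methylpyridinium iodide, Et3N, CH2Cl2, reflux) to the C2-symmetric spiro-dilactone F1, a 1,4-dioxane-2,5-dione of the glycolide type. Its two ester carbonyls are equivalent, so opening either one with allyl alcohol and a catalytic amount of sodium allyloxide gives the same linear dimer. The fallback returns to the route at 22, and compounds 19 to 21 are bypassed.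

**Step 5.** Competing SN2′ displacement would deliver oxygen to C3 and produce the enantiomeric ester, which erodes optical purity without giving a separable by-product; elimination to the diene is the second risk. The fallback avoids substitution at an allylic centre and instead moves the lactone from O5 to O3 on the same face. It sets out from 4, which is opened with aqueous NaOH to the sodium hydroxy-carboxylate F2 and iodolactonised in the same pot (I2, KI, NaHCO3) to iodolactone F3, with the carboxylate entering at C3 and iodine trans at C4. The trans-diaxial iodohydrin is eliminated under Garegg–Samuelsson-type conditions (PPh3, I2, imidazole, toluene, 80 °C) to the mirror-image alkene lactone F4. Dihydroxylation (OsO4 cat., NMO) from the face away from the lactone bridge gives 9, which is ketalised to 10 as in step 7. The route is rejoined at 10.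

**Step 7.** Epoxidation on the wrong face, or opening of the epoxide by water from the wet peracid before the carboxyl can attack, would lower the throughput to 10. The fallback separates the two events and uses a metal-bound hydroxyl to direct the oxidant. It sets out from 6, whose nitrobenzoate is removed by K2CO3 in MeOH to give diol ester F5. VO(acac)2 with tBuOOH gives the syn-epoxy ester F6. Saponification with LiOH and acidification releases 8, which lactonises to 9 and is ketalised to 10.

**Step 8.** Return of the silyl ester or of the free hydroxy acid to lactone 10 before O3 is silylated is the main risk, since the cis O3–H is well placed for it. The fallback passes through a stable ester. It sets out from 10, which is opened with NaOMe in MeOH to the hydroxy methyl ester F7 and silylated (TBSCl, imidazole, DMF) to F8. LiOH hydrolysis then gives 13.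

**Step 9.** β-Elimination of the silyloxy group from the new ketone, or incomplete fragmentation of the hindered lead carboxylate, could lower the yield of 14. The fallback reaches the ketone by reduction and glycol cleavage. It sets out from 10, which is reduced with NaBH4 in EtOH to triol F9 and cleaved with NaIO4 in buffered water to hydroxy ketone F10. Silylation (TBSCl, imidazole, DMF, 0 °C) gives 14.

**Step 14.** Acyl transfer from the benzotriazolide to allyl alcohol is slow at the quaternary centre. That leaves time for the tertiary O1–H of ring A to capture the acyl group in a lactide-type closure, or for the sequence to stall at 21. The fallback replaces acyl transfer to an alcohol by hydrolysis followed by carboxylate alkylation. It sets out from 20, which is diazotised as before to 21 and then hydrolysed (H2O, Et3N, DMAP, THF, 0 °C → rt) to the free acid F11. Hydroxide-type opening of any dilactone formed leads to the same acid, because both its carbonyls are equivalent. O-Alkylation with allyl bromide and Cs2CO3 in DMF, which involves no acyl activation, gives 22.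

## Further compounds

F1 | step 12 | C2-symmetric spiro-dilactone (1,4-dioxane-2,5-dione) from two molecules of 13 | O=C1O[C@]2(C[C@H](O[Si](C)(C)C(C)(C)C)[C@H]3OC(C)(C)O[C@H]3C2)C(=O)O[C@]14C[C@H](O[Si](C)(C)C(C)(C)C)[C@H]5OC(C)(C)O[C@H]5C4
F2 | step 5 | sodium 1,5-dihydroxycyclohex-3-ene-1-carboxylate, 5-OH cis to the carboxylate | O[C@]1(C(=O)[O-])C[C@@H](O)C=CC1.[Na+]
F3 | step 5 | 1,3-hydroxy... iodolactone: 1,3-lactone (C7–O3) with 4-iodo trans to O3 and 5-OH cis to C7 | O[C@]12C[C@H](OC1=O)[C@@H](I)[C@H](O)C2
F4 | step 5 | enantiomer of 4, 1-hydroxy-6-oxabicyclo[3.2.1]oct-3-en-7-one with the lactone oxygen on C3 | O[C@]12C[C@H](OC1=O)C=CC2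
F5 | step 7 | methyl 1,5-dihydroxycyclohex-3-ene-1-carboxylate, 5-OH cis to 1-OH | O[C@]1(C(=O)OC)C[C@H](O)C=CC1
F6 | step 7 | methyl 3,4-epoxy-1,5-dihydroxycyclohexane-1-carboxylate, epoxide cis to both hydroxyls | O[C@]1(C(=O)OC)C[C@H](O)[C@@H]2O[C@@H]2C1
F7 | step 8 | methyl 4,5-O-isopropylidene-ent-quinate | O[C@@]1(C(=O)OC)C[C@H](O)[C@H]2OC(C)(C)O[C@H]2C1
F8 | step 8 | methyl 3-O-TBS-4,5-O-isopropylidene-ent-quinate | O[C@@]1(C(=O)OC)C[C@H](O[Si](C)(C)C(C)(C)C)[C@H]2OC(C)(C)O[C@H]2C1
F9 | step 9 | 1-(hydroxymethyl)-4,5-(isopropylidenedioxy)cyclohexane-1,3-diol from reduction of 10 | O[C@@]1(CO)C[C@H](O)[C@H]2OC(C)(C)O[C@H]2C1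
F10 | step 9 | 3-hydroxy-4,5-(isopropylidenedioxy)cyclohexanone, hydroxyl trans to O4 | O=C1C[C@H](O)[C@H]2OC(C)(C)O[C@H]2C1
F11 | step 14 | diquinate free acid (ring B CO2H; bis-TBS, bis-acetonide) | O[C@@]1(C(=O)O[C@@]2(C(=O)O)C[C@H](O[Si](C)(C)C(C)(C)C)[C@H]3OC(C)(C)O[C@H]3C2)C[C@H](O[Si](C)(C)C(C)(C)C)[C@H]4OC(C)(C)O[C@H]4C1
A1 | alternative 1 | acyclic C4,C5-dialdehyde with C1 MOM ether, methyl ester and C3 benzyl ether | COCO[C@@](CC=O)(C(=O)OC)C[C@H](OCc1ccccc1)C=O
A2 | alternative 1 | protected ent-quinate cis-4,5-diol | COCO[C@@]1(C(=O)OC)C[C@H](OCc2ccccc2)[C@@H](O)[C@@H](O)C1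
A3 | alternative 2 | diethyl L-tartrate | CCOC(=O)[C@H](O)[C@@H](O)C(=O)OCC
A4 | alternative 2 | tartrate-derived 2,6-diketo ester, 3,4-acetonide | CCOC(=O)C(=O)C[C@@H]1OC(C)(C)O[C@H]1C(C)=O
A5 | alternative 2 | 5-dehydroquinate-type aldol, 3,4-acetonide | O[C@@]1(C(=O)OCC)C[C@@H]2OC(C)(C)O[C@H]2C(=O)C1
A6 | alternative 3 | dimer allyl ester with a 3,4-epoxide cis to 5-OH in each ring | O[C@@]1(C(=O)O[C@@]2(C(=O)OCC=C)C[C@H]3O[C@H]3[C@@H](O)C2)C[C@H]4O[C@H]4[C@@H](O)C1
A7 | alternative 3 | penta-allyl-protected target | O[C@@]1(C(=O)O[C@@]2(C(=O)OCC=C)C[C@H](OC(=O)/C=C/c3ccc(OCC=C)c(OCC=C)c3)[C@@H](O)[C@@H](O)C2)C[C@H](OC(=O)/C=C/c4ccc(OCC=C)c(OCC=C)c4)[C@@H](O)[C@@H](O)C1
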